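The constants used here are made up; the flask was simulated.

The ratio of fresh carrier to spent carrier is what this flask is examined on.

    spent carrier + salt in the second phase ⇌ fresh carrier + spent salt in the second phase (K1 = 0.42, k1 = 500 /M/h)
    crystals ⇌ target, rate k2*(cs2 - [target]) while solid is left; crystals form when [target] > cs2 (cs2 = 0.28 mM, k2 = 6.5 /h)
    starting material + fresh carrier → target + spent carrier (k3 = 220 /M/h)
    starting material + target → side product (k4 = 23 /M/h)
    fresh carrier ⇌ dormant form (K5 = 0.61, k5 = 0.023 /h)

starting material 20 mM; salt in the second phase 2.00 equiv; spent carrier 5.3 mol%; time 10 h; volume of the second phase over the first 1.0

- in percentages every species weighs as the starting material in it: one side product counts as two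
- for target the crystals are counted in
- in the second phase: salt in the second phase, spent salt in the second phase; everything else is in the first
- charges count per volume of the first phase; a concentration in a rate is the amount of a species over the volume of its own phase; every rate counts per litre of the first phase
- as a solid, counted per litre of solution: crystals
- run time (flask): 10 h

- cedar: doubling the amount of salt in the second phase, all else as stated
- alder: doubling the solubility in step 2, all else as stated
- larch: doubling the dissolution coefficient of step 2, all else as stated

* the target and crystals together standing at 10 h, as a percentage of the starting material charged
* the change that raises the amount of target and crystals together at 10 h, in percent of the starting material charged most ("none" if none brings more than 2 percentage points) (cedar / alder / larch / none)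
* amount of target and crystals together at 10 h, in percent of the starting material charged, after alder

Is the exchange at balance during the run? I assume so for the reckoning: as charged, spent carrier has a half-life of 2.1 min by the forward exchange, shorter than the 9.45 min of fresh carrier in the turnover step. So, the phases being equal in volume, I take c(fresh carrier)/c(spent carrier) as the exchange constant times c(salt in the second phase)/c(spent salt in the second phase).

What must the end look like? Each turnover spends one salt, so if each starting material turned over once through the carrier, one equivalent would be spent and the rest would stand beside it, the salt taken up by the carrier charge being left aside. The ratio is then 0.420: the full-turnover ratio, the exchange constant times salt left over salt spent at complete turnover.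

How fast does the flask go there? With the carrier wholly fresh, starting material falls at a pseudo-first-order 0.233 /h. That pace is multiplied by the fresh share, ratio over one plus ratio, and the share shrinks as salt is spent. I leave the dormant form out of that share, its forward half-life of 30 h being longer than the run, so the share is reckoned high. Integrating this by hand, a turnover of 0.7 takes 8.66 h, which is less than the run time. I commit to a little above 0.7 turned over through the carrier at 10 h.

Is that the yield? No, it is turnover, not target kept. Dissolved target has a half-life of 1.5 h by the side step with starting material as charged, short against the run, so some is lost, and I put no figure on that.

Which change helps? Cedar lifts the full-turnover ratio to 1.26. Alder and larch change step 2, which does not enter the full-turnover ratio.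

The forecast gives 60% (54% to 66%), names cedar, and gives 56% after alder (50% to 62%), holding that “doubling the solubility only feeds the side reaction”. Its yield is a different quantity from my turnover.

The simulation gives 60.7%. The best change is cedar, at 8.5 percentage points, against −3.9 points for alder and 1.7 points for larch. After alder the flask stands at 56.8%.

The flask at 100 h, with 53.0% of its salt left, reads fresh over spent carrier 0.474, beside the full-turnover ratio 0.420. The neighbour with 21 mol% of spent carrier has the same salt equivalents, hence the same reckoned 0.420, but a pace of 0.924 /h, so its turnover of 0.7 is reckoned at about 2.19 h. That neighbour ends with 3.3% of its starting material left and 88.0% as target and crystals, and its fresh over spent carrier reads 0.421.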